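Start with Thursday's flask: it stands at 60 °C, as the alpha run did, so no temperature correction comes in.

in all of them: substrate 0.36 M

|  | reagent | temperature | remark | time |
|---|---|---|---|---|
| gamma | 0.36 M | 35 °C | run made earlier |  |
| alpha | 1.4 M | 60 °C | run made earlier |  |
| Friday's | 0.720 M | 80 °C |  | 10 min |
| Thursday's | 0.720 M | 60 °C |  | 10 min |
| Wednesday's | 0.720 M | 40 °C |  | 10 min |

| run | time / min | bis adduct / % |
|---|---|---|
| gamma | 10.0 | 3 |
| gamma | 30.0 | 12 |
| gamma | 50.0 | 17 |
| gamma | 80.0 | 22 |
| alpha | 5.00 | 62 |
| alpha | 10.0 | 86 |
| alpha | 15.0 | 97 |
| alpha | 20.0 | 98 |

(scatter of a reading: 1.5 percentage points)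

* the flask that comes out highest in amount of bis adduct, in percent of the substrate charged, or "all alike" when all lie within 1.5 percentage points (Friday's / Thursday's / Wednesday's / all alike)
* bis adduct at the end, in percent of the substrate charged, Friday's
* bis adduct at the end, in percent of the substrate charged, Thursday's
* bis adduct at the end, in percent of the substrate charged, Wednesday's

- the numbers in the tables scatter with a standard deviation of 1.5 percentage points
- a reading or a percentage of bis adduct counts all its forms, free or not

*Which clock do you read, minutes?*

No. Suppose each bis adduct takes two reagent, one addition after the other, through an intermediate, with each rate proportional to c(reagent). Compare the making and the using of that intermediate at one moment: c(reagent) stands in both and cancels, leaving a selectivity factor times a ratio of concentrations. So, at one temperature, the path runs on the area under c(reagent) against time, not on minutes.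

*Put a number on it.*

Take the alpha run's reading of 62% at 5.00 min. Two reagent per bis adduct makes 0.446 M spent. A straight fall then gives a mean c(reagent) of 1.18 M and an area of 353 M·s. That is the reagent-time that buys the alpha run's first reading.

*And Thursday's flask?*

The same spend from 0.720 M gives a mean of 0.497 M, so I reckon Thursday's flask needs 11.8 min for that reading, longer than its 10 min. A straight line through the origin scales the reading to 52.3%.

*You charged nothing for reagent held in the intermediate.*

True, and the same loss counts for more against 0.720 M than against 1.4 M. I commit to about 52.3% and expect the flask lower.

*Friday's and Wednesday's flasks?*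

No run stands at their temperatures, so this comparison gives no figure for them. I expect the hottest flask, Friday's, to be highest.

The forecast also names Friday's, with 89%, 57% and 13% for Friday's, Thursday's and Wednesday's flasks, reasoning: “The gamma run levels off as if two reagents are used per substrate.” For Thursday's flask its figure stands above mine.

The flasks give 74.4%, 47.1% and 12.9% in that order, with Friday's highest.

    substrate + reagent → single product (k = 0.0102 /M/s, Ea = 73.0 kJ/mol)
    reagent + single product → bis adduct (k = 0.00505 /M/s, Ea = 50.0 kJ/mol)
    crystals ⇌ bis adduct, rate k3*(cs3 - [bis adduct]) while solid is left; crystals form when [bis adduct] > cs3 (solubility = 0.260 M, k = 0.991 /s)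
    (constants at 60 °C)

In Thursday's flask, single product was being made 2.88 times as fast as it was used at 1.59 min, and by 10.0 min that ratio had dropped to 0.455, with 43.2% standing as single product and 9.72% as substrate. Reagent in Thursday's flask fell to 31.3% of its charge by then, a reagent-time of 232 M·s, less than the 353 M·s carried from the alpha run; the same flask read at 25 min had reagent at 15.5%, a reagent-time of 383 M·s, past that mark, and bis adduct at 71.4%.

The readings stem from a simulated flask for substances that don't exist.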